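**Plan**
- Retrosynthesis: the C4 ketone is taken back to a silyl-protected carbinol and the C7 phenol to its MOM ether. Ring C is then cut at C8a–O1, the chain at C3–C4 (aldol), and the prenyl group at its bond to C8.
- Enabling feature: in ring C, O1 joins the aromatic carbon C8a of ring A to the stereogenic benzylic carbon C2. An aryl bromide at C8a and a free (S)-carbinol at C2 can therefore be joined last, without touching the C2–O bond.
- Forward: ring A comes from 2-bromo-4-hydroxybenzaldehyde and is prenylated between Br and OMOM by directed metalation. Rings B and D come together as a purchased 2,2-dimethylchromene nitrile, converted into the 6-acetyl compound.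
- Aldol union, silylation and ketone reduction follow. Ring C is the only ring made, by palladium-catalysed aryl etherification; desilylation, C4 oxidation and MOM removal finish the route.
- Stereochemistry: C2 (S) comes from catalyst-controlled asymmetric transfer hydrogenation of aryl ketone 14 and is retained through ring closure. The C4 carbinol is carried as an epimer mixture and erased by oxidation.

Key step: step 8

Assumption: 1, 4 and 9 are purchased; compounds 13 to 17 are handled as mixtures at the oxygen-bearing carbon that becomes C4, which converge at ketone 18.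

**Step 1**
Reactants: 1 2-bromo-4-hydroxybenzaldehyde
Product: 2 2-bromo-4-(methoxymethoxy)benzaldehyde
Conditions: MOMCl, iPr2NEt, CH2Cl2, 0 °C to rt
Reagents that add atoms: chloromethyl methyl ether, COCCl
Why: Base-mediated O-alkylation (Williamson ether synthesis) of the acidic para-formyl phenol should be clean, and the MOM ether is both base-stable and an ortho-directing group for step 3.

**Step 2**
Reactants: 2 2-bromo-4-(methoxymethoxy)benzaldehyde
Product: 3 2-[2-bromo-4-(methoxymethoxy)phenyl]-1,3-dioxolane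
Conditions: TMSOCH2CH2OTMS, TMSOTf (3 mol%), CH2Cl2, −78 to −20 °C; pyridine quench
Reagents that add atoms: 1,2-bis(trimethylsilyloxy)ethane, C[Si](C)(C)OCCO[Si](C)(C)C
Why: Silyl-triflate-catalysed acetalisation with the bis-silyl ether of the diol is aprotic and driven by disiloxane formation, so the aldehyde is masked against the amide base and organometallics of step 3 without loss of the aryl MOM ether.

**Step 3**
Reactants: 3 2-[2-bromo-4-(methoxymethoxy)phenyl]-1,3-dioxolane; 4 prenyl bromide (1-bromo-3-methylbut-2-ene)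
Product: 8 2-bromo-4-(methoxymethoxy)-3-(3-methylbut-2-enyl)benzaldehyde, via the C3 aryllithium 5 (not isolated), via the C3 arylcopper 6 (not isolated), via the prenylated dioxolane 7 (not isolated)
Conditions: 3 added to LiN(iPr)2 (1.1 equiv), THF, −78 °C; CuBr·SMe2 (1.1 equiv), −78 °C; 4, −78 to 0 °C; then 1 M aq HCl, THF, rt
Reagents that add atoms: water, O
Why: Directed ortho-metalation removes the ring proton at C3, the only one flanked by both bromine and the MOM-oxy group, with an amide base that does not exchange bromine; at −78 °C the ortho-bromoaryllithium is kept from losing LiBr, the arylcopper formed by transmetalation attacks prenyl bromide at its primary carbon (SN2 allylation), and the dilute acid work-up hydrolyses the dioxolane while the aryl MOM ether stays.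

**Step 4**
Reactants: 9 2,2-dimethyl-2H-chromene-6-carbonitrile
Product: 11 1-(2,2-dimethyl-2H-chromen-6-yl)ethanone, via the bromomagnesium ketimide 10 (not isolated)
Conditions: MeMgBr (2.5 equiv), THF/toluene, 60 °C; then 1 M aq HCl, 0 °C to rt
Reagents that add atoms: methylmagnesium bromide, C[Mg]Br; water, O
Why: Grignard addition to the aryl nitrile stops at the N-magnesio ketimine, which cannot add a second equivalent and is hydrolysed to the methyl ketone on acidic work-up.

**Step 5**
Reactants: 11 1-(2,2-dimethyl-2H-chromen-6-yl)ethanone; 8 2-bromo-4-(methoxymethoxy)-3-(3-methylbut-2-enyl)benzaldehyde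
Product: 13 (±)-3-[2-bromo-4-(methoxymethoxy)-3-(3-methylbut-2-enyl)phenyl]-1-(2,2-dimethyl-2H-chromen-6-yl)-3-hydroxypropan-1-one, via the lithium enolate 12 (not isolated)
Conditions: LiN(iPr)2 (1.05 equiv), THF, −78 °C; then 8, −78 °C; AcOH quench at −78 °C
Reagents that add atoms: none
Why: A directed (crossed) aldol addition of the preformed lithium enolate to the non-enolisable aldehyde forms the C3–C4 bond under kinetic control, the cold acetic acid quench forestalling retro-aldol cleavage and dehydration, and the new carbinol centre may be racemic because it is oxidised later.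

**Step 6**
Reactants: 13 (±)-3-[2-bromo-4-(methoxymethoxy)-3-(3-methylbut-2-enyl)phenyl]-1-(2,2-dimethyl-2H-chromen-6-yl)-3-hydroxypropan-1-one
Product: 14 (±)-3-[2-bromo-4-(methoxymethoxy)-3-(3-methylbut-2-enyl)phenyl]-3-(tert-butyldimethylsilyloxy)-1-(2,2-dimethyl-2H-chromen-6-yl)propan-1-one
Conditions: TBSOTf, 2,6-lutidine, CH2Cl2, −78 °C
Reagents that add atoms: tert-butyldimethylsilyl trifluoromethanesulfonate, CC(C)(C)[Si](C)(C)OS(=O)(=O)C(F)(F)F
Why: A silyl triflate with a hindered pyridine base silylates the secondary benzylic hydroxyl at low temperature faster than the β-hydroxy ketone can eliminate, giving a base-stable ether that blocks retro-aldol chemistry in steps 7 and 8.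

**Step 7**
Reactants: 14 (±)-3-[2-bromo-4-(methoxymethoxy)-3-(3-methylbut-2-enyl)phenyl]-3-(tert-butyldimethylsilyloxy)-1-(2,2-dimethyl-2H-chromen-6-yl)propan-1-one
Product: 15 (1S)-3-[2-bromo-4-(methoxymethoxy)-3-(3-methylbut-2-enyl)phenyl]-3-(tert-butyldimethylsilyloxy)-1-(2,2-dimethyl-2H-chromen-6-yl)propan-1-ol (either C3 epimer)
Conditions: RuCl[(S,S)-TsDPEN](p-cymene) (2 mol%), HCO2H/Et3N (5:2), CH2Cl2, 30 °C
Reagents that add atoms: none
Why: Noyori–Ikariya asymmetric transfer hydrogenation delivers hydride from ruthenium and a proton from the ligand N–H to one face of the aryl ketone through a six-membered transition state in which the ketone aryl group lies against the η6-arene, so the (S,S) ligand should give the (1S) carbinol under catalyst control irrespective of the remote silyloxy centre, while the alkenes, the aryl bromide and both ethers are not touched.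

**Step 8**
Reactants: 15 (1S)-3-[2-bromo-4-(methoxymethoxy)-3-(3-methylbut-2-enyl)phenyl]-3-(tert-butyldimethylsilyloxy)-1-(2,2-dimethyl-2H-chromen-6-yl)propan-1-ol
Product: 16 (2S)-4-(tert-butyldimethylsilyloxy)-2-(2,2-dimethyl-2H-chromen-6-yl)-7-(methoxymethoxy)-8-(3-methylbut-2-enyl)chroman (either C4 epimer)
Conditions: Pd(OAc)2 (5 mol%), rac-2-(di-tert-butylphosphino)-1,1'-binaphthyl (6 mol%), Cs2CO3 (1.5 equiv), toluene, 80 °C
Reagents that add atoms: none
Why: Pd(OAc)2 is reduced in the flask to a zerovalent palladium monophosphine complex that inserts into the C8a–Br bond; Cs2CO3 deprotonates the bound C2 hydroxyl, and the resulting seven-membered aryl palladium alkoxide undergoes C–O reductive elimination. The closest known reaction type is the Buchwald–Hartwig-type intramolecular palladium-catalysed etherification of aryl bromides with secondary alcohols, which is established for chromans and 2-aryl chromans from 3-(2-bromoaryl)propan-1-ols. Ring C closes in the six-membered mode by bond formation between the alkoxide oxygen and the ipso carbon C8a, the new ring holding O1, C2, C3, C4, C4a and C8a. No stereocentre is created: the C2–O bond is never broken, so the (S) configuration set in step 7 is carried over unchanged and the C4 epimers pass through as a mixture. The step needs reductive elimination to outrun β-hydride elimination from the benzylic alkoxide, which would return ketone 14 and debrominated arene; the bulky, electron-rich di-tert-butyl biaryl phosphine and the steric compression from the two ortho substituents at C8a both favour reductive elimination. The spectator groups should stay out of the way because insertion into the C8 prenyl double bond would require a four-membered or a five-membered endo closure, and because the C4 oxygen is held as a TBS ether so that carbonate cannot start retro-aldol cleavage or dehydration.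

**Step 9**
Reactants: 16 (2S)-4-(tert-butyldimethylsilyloxy)-2-(2,2-dimethyl-2H-chromen-6-yl)-7-(methoxymethoxy)-8-(3-methylbut-2-enyl)chroman
Product: 17 (2S)-2-(2,2-dimethyl-2H-chromen-6-yl)-7-(methoxymethoxy)-8-(3-methylbut-2-enyl)chroman-4-ol (either C4 epimer)
Conditions: Bu4NF, THF, 0 °C to rt; water work-up
Reagents that add atoms: none
Why: Fluoride cleaves the alkyl TBS ether through pentacoordinate silicon, while the aryl MOM ether, the alkenes and the C2 centre are inert to these conditions.

**Step 10**
Reactants: 17 (2S)-2-(2,2-dimethyl-2H-chromen-6-yl)-7-(methoxymethoxy)-8-(3-methylbut-2-enyl)chroman-4-ol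
Product: 18 (2S)-2-(2,2-dimethyl-2H-chromen-6-yl)-7-(methoxymethoxy)-8-(3-methylbut-2-enyl)chroman-4-one
Conditions: Dess–Martin periodinane, pyridine, CH2Cl2, 0 °C to rt
Reagents that add atoms: none
Why: Dess–Martin oxidation converts both C4 epimers of the benzylic alcohol into the single ketone under pyridine-buffered, near-neutral conditions that should not enolise the product enough to open ring C, so C2 should keep its configuration.

**Step 11**
Reactants: 18 (2S)-2-(2,2-dimethyl-2H-chromen-6-yl)-7-(methoxymethoxy)-8-(3-methylbut-2-enyl)chroman-4-one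
Product: 19 (2S)-2-(2,2-dimethyl-2H-chromen-6-yl)-7-hydroxy-8-(3-methylbut-2-enyl)chroman-4-one (CNP0156801.1)
Conditions: 3 M aq HCl, MeOH, rt to 40 °C
Reagents that add atoms: none
Why: Acid-catalysed acetal exchange with methanol releases the phenol from its MOM ether as dimethoxymethane under mild conditions of the kind used for prenylated flavanones and chromenes, and since flavanones lose their C2 configuration by base-induced ring opening and not in dilute acid, the (2S) centre should survive.

**Compound list**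
1 | 2-bromo-4-hydroxybenzaldehyde | O=Cc1ccc(O)cc1Br | starting material
2 | 2-bromo-4-(methoxymethoxy)benzaldehyde | COCOc1ccc(C=O)c(Br)c1 | intermediate
3 | 2-[2-bromo-4-(methoxymethoxy)phenyl]-1,3-dioxolane | COCOc1ccc(C2OCCO2)c(Br)c1 | intermediate
4 | prenyl bromide (1-bromo-3-methylbut-2-ene) | CC(C)=CCBr | starting material
5 | [2-bromo-3-(1,3-dioxolan-2-yl)-6-(methoxymethoxy)phenyl]lithium | [Li]c1c(Br)c(C2OCCO2)ccc1OCOC | intermediate
6 | [2-bromo-3-(1,3-dioxolan-2-yl)-6-(methoxymethoxy)phenyl]copper | [Cu]c1c(Br)c(C2OCCO2)ccc1OCOC | intermediate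
7 | 2-[2-bromo-4-(methoxymethoxy)-3-(3-methylbut-2-enyl)phenyl]-1,3-dioxolane | CC(C)=CCc1c(OCOC)ccc(C2OCCO2)c1Br | intermediate
8 | 2-bromo-4-(methoxymethoxy)-3-(3-methylbut-2-enyl)benzaldehyde | CC(C)=CCc1c(OCOC)ccc(C=O)c1Br | intermediate
9 | 2,2-dimethyl-2H-chromene-6-carbonitrile | N#Cc1ccc2c(c1)C=CC(C)(C)O2 | starting material
10 | bromomagnesium N-[1-(2,2-dimethyl-2H-chromen-6-yl)ethylidene]amide | CC(=N[Mg]Br)c1ccc2c(c1)C=CC(C)(C)O2 | intermediate
11 | 1-(2,2-dimethyl-2H-chromen-6-yl)ethanone | CC(=O)c1ccc2c(c1)C=CC(C)(C)O2 | intermediate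
12 | lithium 1-(2,2-dimethyl-2H-chromen-6-yl)ethen-1-olate | [Li]OC(=C)c1ccc2c(c1)C=CC(C)(C)O2 | intermediate
13 | (±)-3-[2-bromo-4-(methoxymethoxy)-3-(3-methylbut-2-enyl)phenyl]-1-(2,2-dimethyl-2H-chromen-6-yl)-3-hydroxypropan-1-one | CC(C)=CCc1c(OCOC)ccc(C(O)CC(=O)c2ccc3c(c2)C=CC(C)(C)O3)c1Br | intermediate
14 | (±)-3-[2-bromo-4-(methoxymethoxy)-3-(3-methylbut-2-enyl)phenyl]-3-(tert-butyldimethylsilyloxy)-1-(2,2-dimethyl-2H-chromen-6-yl)propan-1-one | CC(C)=CCc1c(OCOC)ccc(C(O[Si](C)(C)C(C)(C)C)CC(=O)c2ccc3c(c2)C=CC(C)(C)O3)c1Br | intermediate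
15 | (1S)-3-[2-bromo-4-(methoxymethoxy)-3-(3-methylbut-2-enyl)phenyl]-3-(tert-butyldimethylsilyloxy)-1-(2,2-dimethyl-2H-chromen-6-yl)propan-1-ol, either C3 epimer | CC(C)=CCc1c(OCOC)ccc(C(O[Si](C)(C)C(C)(C)C)C[C@H](O)c2ccc3c(c2)C=CC(C)(C)O3)c1Br | intermediate
16 | (2S)-4-(tert-butyldimethylsilyloxy)-2-(2,2-dimethyl-2H-chromen-6-yl)-7-(methoxymethoxy)-8-(3-methylbut-2-enyl)chroman, either C4 epimer | CC(C)=CCc1c(OCOC)ccc2c1O[C@H](c1ccc3c(c1)C=CC(C)(C)O3)CC2O[Si](C)(C)C(C)(C)C | intermediate
17 | (2S)-2-(2,2-dimethyl-2H-chromen-6-yl)-7-(methoxymethoxy)-8-(3-methylbut-2-enyl)chroman-4-ol, either C4 epimer | CC(C)=CCc1c(OCOC)ccc2c1O[C@H](c1ccc3c(c1)C=CC(C)(C)O3)CC2O | intermediate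
18 | (2S)-2-(2,2-dimethyl-2H-chromen-6-yl)-7-(methoxymethoxy)-8-(3-methylbut-2-enyl)chroman-4-one | CC(C)=CCc1c(OCOC)ccc2c1O[C@H](c1ccc3c(c1)C=CC(C)(C)O3)CC2=O | intermediate
19 | (2S)-2-(2,2-dimethyl-2H-chromen-6-yl)-7-hydroxy-8-(3-methylbut-2-enyl)chroman-4-one | CC(C)=CCc1c(O)ccc2c1O[C@H](c1ccc3c(c1)C=CC(C)(C)O3)CC2=O | target

**Step count and risks**
Total steps: 11. Longest linear sequence: 10 steps (steps 1 to 3 and 5 to 11, from 1 to 19); the chromene ketone 11 is a one-step branch.

Step 8 (key step). What may go wrong is β-hydride elimination from the palladium alkoxide, or slow oxidative addition and reductive elimination at the doubly ortho-substituted C8a, so that ketone formation and debromination outpace ring closure. The fallback closes ring C from the other side, at O1–C2, by Mitsunobu inversion. It sets out from ketone 14, which is reduced with the enantiomeric catalyst RuCl[(R,R)-TsDPEN](p-cymene) in HCO2H/Et3N to (1R)-3-[2-bromo-4-(methoxymethoxy)-3-(3-methylbut-2-enyl)phenyl]-3-(tert-butyldimethylsilyloxy)-1-(2,2-dimethyl-2H-chromen-6-yl)propan-1-ol F1. Deprotonation with n-BuLi, bromine–lithium exchange with t-BuLi in THF at −78 °C, borylation with B(OMe)3 and oxidation with H2O2/NaOH should give (1R)-3-(tert-butyldimethylsilyloxy)-1-(2,2-dimethyl-2H-chromen-6-yl)-3-[2-hydroxy-4-(methoxymethoxy)-3-(3-methylbut-2-enyl)phenyl]propan-1-ol F2. PPh3 and diisopropyl azodicarboxylate in THF at 0 °C should then close ring C with inversion at C2 and return to the route at flavan 16. Partial ionisation of the para-alkoxybenzylic oxyphosphonium ion would erode the enantiomeric purity and is to be limited by low temperature.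

Step 3. What may go wrong is loss of LiBr from the ortho-bromoaryllithium (aryne formation), bromine migration between lithiated and unlithiated arene, or allylation at the tertiary end of prenyl bromide. The fallback delivers the carbon chain to C3 by sigmatropic rearrangement and completes the prenyl group by olefin metathesis. It sets out from 1: allyl bromide and K2CO3 in acetone give 4-(allyloxy)-2-bromobenzaldehyde F3. Aromatic Claisen rearrangement in N,N-diethylaniline at 190 °C should favour migration to the ortho carbon on the bromine side and give 3-allyl-2-bromo-4-hydroxybenzaldehyde F4 after removal of the C5 isomer. MOMCl and iPr2NEt give 3-allyl-2-bromo-4-(methoxymethoxy)benzaldehyde F5. Cross-metathesis with 2-methylbut-2-ene (second-generation Grubbs catalyst, CH2Cl2, 40 °C) should turn the allyl into the prenyl group and return to the route at aldehyde 8.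

Step 11. What may go wrong is an acid-promoted side reaction during MOM cleavage: cyclisation of the C8 prenyl group onto the freed C7 phenol, addition of methanol across the chromene double bond, or slow opening of ring C. The fallback changes the C7 protecting group to a silyl ether, so that the last step is a buffered fluoride cleavage. It sets out from aldehyde 8, where the acid step meets neither the chromene nor ring C, although the prenyl group ortho to the freed phenol is still exposed to acid there.
- HCl in MeOH at rt should give 2-bromo-4-hydroxy-3-(3-methylbut-2-enyl)benzaldehyde F6, and TIPSCl with imidazole in DMF should give 2-bromo-3-(3-methylbut-2-enyl)-4-(triisopropylsilyloxy)benzaldehyde F7.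
- Aldol addition of enolate 12 as in step 5 gives (±)-3-[2-bromo-3-(3-methylbut-2-enyl)-4-(triisopropylsilyloxy)phenyl]-1-(2,2-dimethyl-2H-chromen-6-yl)-3-hydroxypropan-1-one F8.
- TESOTf with 2,6-lutidine gives (±)-3-[2-bromo-3-(3-methylbut-2-enyl)-4-(triisopropylsilyloxy)phenyl]-1-(2,2-dimethyl-2H-chromen-6-yl)-3-(triethylsilyloxy)propan-1-one F9.
- Transfer hydrogenation as in step 7 gives (1S)-3-[2-bromo-3-(3-methylbut-2-enyl)-4-(triisopropylsilyloxy)phenyl]-1-(2,2-dimethyl-2H-chromen-6-yl)-3-(triethylsilyloxy)propan-1-ol F10.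
- The palladium etherification of step 8 gives (2S)-2-(2,2-dimethyl-2H-chromen-6-yl)-8-(3-methylbut-2-enyl)-4-(triethylsilyloxy)-7-(triisopropylsilyloxy)chroman F11.
- HF·pyridine buffered with pyridine in THF at 0 °C should remove the alkyl triethylsilyl group in preference to the aryl silyl ether and give (2S)-2-(2,2-dimethyl-2H-chromen-6-yl)-8-(3-methylbut-2-enyl)-7-(triisopropylsilyloxy)chroman-4-ol F12.
- Dess–Martin oxidation gives (2S)-2-(2,2-dimethyl-2H-chromen-6-yl)-8-(3-methylbut-2-enyl)-7-(triisopropylsilyloxy)chroman-4-one F13.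
- Bu4NF buffered with AcOH in THF at 0 °C cleaves the aryl silyl ether and returns to the route at target 19.

**Further compounds**
F1 | step 8 | (1R)-3-[2-bromo-4-(methoxymethoxy)-3-(3-methylbut-2-enyl)phenyl]-3-(tert-butyldimethylsilyloxy)-1-(2,2-dimethyl-2H-chromen-6-yl)propan-1-ol | CC(C)=CCc1c(OCOC)ccc(C(O[Si](C)(C)C(C)(C)C)C[C@@H](O)c2ccc3c(c2)C=CC(C)(C)O3)c1Br
F2 | step 8 | (1R)-3-(tert-butyldimethylsilyloxy)-1-(2,2-dimethyl-2H-chromen-6-yl)-3-[2-hydroxy-4-(methoxymethoxy)-3-(3-methylbut-2-enyl)phenyl]propan-1-ol | CC(C)=CCc1c(OCOC)ccc(C(O[Si](C)(C)C(C)(C)C)C[C@@H](O)c2ccc3c(c2)C=CC(C)(C)O3)c1O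
F3 | step 3 | 4-(allyloxy)-2-bromobenzaldehyde | C=CCOc1ccc(C=O)c(Br)c1
F4 | step 3 | 3-allyl-2-bromo-4-hydroxybenzaldehyde | C=CCc1c(O)ccc(C=O)c1Br
F5 | step 3 | 3-allyl-2-bromo-4-(methoxymethoxy)benzaldehyde | C=CCc1c(OCOC)ccc(C=O)c1Br
F6 | step 11 | 2-bromo-4-hydroxy-3-(3-methylbut-2-enyl)benzaldehyde | CC(C)=CCc1c(O)ccc(C=O)c1Br
F7 | step 11 | 2-bromo-3-(3-methylbut-2-enyl)-4-(triisopropylsilyloxy)benzaldehyde | CC(C)=CCc1c(O[Si](C(C)C)(C(C)C)C(C)C)ccc(C=O)c1Br
F8 | step 11 | (±)-3-[2-bromo-3-(3-methylbut-2-enyl)-4-(triisopropylsilyloxy)phenyl]-1-(2,2-dimethyl-2H-chromen-6-yl)-3-hydroxypropan-1-one | CC(C)=CCc1c(O[Si](C(C)C)(C(C)C)C(C)C)ccc(C(O)CC(=O)c2ccc3c(c2)C=CC(C)(C)O3)c1Br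
F9 | step 11 | (±)-3-[2-bromo-3-(3-methylbut-2-enyl)-4-(triisopropylsilyloxy)phenyl]-1-(2,2-dimethyl-2H-chromen-6-yl)-3-(triethylsilyloxy)propan-1-one | CC(C)=CCc1c(O[Si](C(C)C)(C(C)C)C(C)C)ccc(C(O[Si](CC)(CC)CC)CC(=O)c2ccc3c(c2)C=CC(C)(C)O3)c1Br
F10 | step 11 | (1S)-3-[2-bromo-3-(3-methylbut-2-enyl)-4-(triisopropylsilyloxy)phenyl]-1-(2,2-dimethyl-2H-chromen-6-yl)-3-(triethylsilyloxy)propan-1-ol | CC(C)=CCc1c(O[Si](C(C)C)(C(C)C)C(C)C)ccc(C(O[Si](CC)(CC)CC)C[C@H](O)c2ccc3c(c2)C=CC(C)(C)O3)c1Br
F11 | step 11 | (2S)-2-(2,2-dimethyl-2H-chromen-6-yl)-8-(3-methylbut-2-enyl)-4-(triethylsilyloxy)-7-(triisopropylsilyloxy)chroman | CC(C)=CCc1c(O[Si](C(C)C)(C(C)C)C(C)C)ccc2c1O[C@H](c1ccc3c(c1)C=CC(C)(C)O3)CC2O[Si](CC)(CC)CC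
F12 | step 11 | (2S)-2-(2,2-dimethyl-2H-chromen-6-yl)-8-(3-methylbut-2-enyl)-7-(triisopropylsilyloxy)chroman-4-ol | CC(C)=CCc1c(O[Si](C(C)C)(C(C)C)C(C)C)ccc2c1O[C@H](c1ccc3c(c1)C=CC(C)(C)O3)CC2O
F13 | step 11 | (2S)-2-(2,2-dimethyl-2H-chromen-6-yl)-8-(3-methylbut-2-enyl)-7-(triisopropylsilyloxy)chroman-4-one | CC(C)=CCc1c(O[Si](C(C)C)(C(C)C)C(C)C)ccc2c1O[C@H](c1ccc3c(c1)C=CC(C)(C)O3)CC2=O
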